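**Strategy.** Everything rests on disconnecting the C4–C4a bond of ring C while C4 is held at the carboxylic oxidation level as a ketene dithioacetal (C3=C4). The feature used is that C4 lies between the enolisable stereocentre C3 and C4a, the ring A carbon para to the 7-hydroxyl and ortho to O1. In one operation a chiral phosphoric acid protonates C3, setting its configuration, and the resulting C4 dithianylium ion is captured by C4a, closing ring C. The product is the isoflavanone masked as a 1,3-dithiane, which locks C3 against epimerisation. The precursor is an open aryl ether assembled from a bromopaeonol, resorcinol, a prenylstannane and a silyldithiane.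

Key step: step 6

Remark 1: the sense of induction of the chiral acid in step 6 cannot be derived a priori; the acid is taken as whichever antipode delivers the (3S) product in a first small-scale run.
Remark 2: 1-(5-bromo-2-hydroxy-4-methoxyphenyl)ethanone is taken as a catalogue compound (otherwise it is one NBS bromination from paeonol).

Step 1
Reactants: 1 1-(5-bromo-2-hydroxy-4-methoxyphenyl)ethanone
Product: 2 1-[5-bromo-4-methoxy-2-(methoxymethoxy)phenyl]ethanone
Conditions: MOMCl, K2CO3, acetone, reflux
Reagents that add atoms: chloromethyl methyl ether (MOMCl), COCCl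
Why: O-alkylation of the chelated phenoxide (Williamson-type acetal formation) masks the 2'-oxygen, which would otherwise close a benzofuran-3-one in step 3 and capture the cation in step 6.

Step 2
Reactants: 2 1-[5-bromo-4-methoxy-2-(methoxymethoxy)phenyl]ethanone
Product: 4 2-bromo-1-[5-bromo-4-methoxy-2-(methoxymethoxy)phenyl]ethanone, via trimethylsilyl enol ether 3 (not isolated)
Conditions: LiHMDS, TMSCl, THF, −78 °C; then NBS, −78 to 0 °C
Reagents that add atoms: N-bromosuccinimide (NBS), O=C1CCC(=O)N1Br
Why: α-bromination of a ketone through its kinetic silyl enol ether should be fast and clean at low temperature, and it generates no HBr (which would cleave the MOM ether) and leaves the electron-rich ring untouched.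

Step 3
Reactants: 4 2-bromo-1-[5-bromo-4-methoxy-2-(methoxymethoxy)phenyl]ethanone; 5 resorcinol (benzene-1,3-diol)
Product: 6 1-[5-bromo-4-methoxy-2-(methoxymethoxy)phenyl]-2-(3-hydroxyphenoxy)ethanone
Conditions: 5 (5 equiv), K2CO3, acetone, rt to 45 °C
Reagents that add atoms: none
Why: Williamson ether synthesis (SN2 of a phenoxide on a phenacyl bromide) forms the O1–C2 bond, and the excess of resorcinol should hold the reaction at the mono-ether, leaving the future 7-OH free.

Step 4
Reactants: 6 1-[5-bromo-4-methoxy-2-(methoxymethoxy)phenyl]-2-(3-hydroxyphenoxy)ethanone; 7 tributyl(3-methylbut-2-en-1-yl)stannane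
Product: 8 2-(3-hydroxyphenoxy)-1-[4-methoxy-2-(methoxymethoxy)-5-(3-methylbut-2-en-1-yl)phenyl]ethanone
Conditions: Pd(PPh3)4 (5 mol%), DMF, 95 °C
Reagents that add atoms: none
Why: Stille coupling of the aryl bromide with the prenylstannane under neutral conditions should tolerate the phenol and the ketone, and reductive elimination at the less substituted allyl terminus should give the linear prenyl group.

Step 5
Reactants: 8 2-(3-hydroxyphenoxy)-1-[4-methoxy-2-(methoxymethoxy)-5-(3-methylbut-2-en-1-yl)phenyl]ethanone; 9 2-(trimethylsilyl)-1,3-dithiane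
Product: 11 3-{2-(1,3-dithian-2-ylidene)-2-[4-methoxy-2-(methoxymethoxy)-5-(3-methylbut-2-en-1-yl)phenyl]ethoxy}phenol, via lithium beta-silyl alkoxide 10 (not isolated)
Conditions: 9 (2.3 equiv), n-BuLi, THF, −78 to 0 °C; then 8, −78 °C to rt
Reagents that add atoms: none
Why: Peterson olefination (addition of the silyl-stabilised dithianyl anion to the ketone, then syn-elimination of lithium trimethylsilanolate) installs C4 as a ketene dithioacetal; one equivalent of the anion is consumed by the phenol, and the symmetric dithiane terminus means the alkene has no E/Z isomers.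

Step 6
Reactants: 11 3-{2-(1,3-dithian-2-ylidene)-2-[4-methoxy-2-(methoxymethoxy)-5-(3-methylbut-2-en-1-yl)phenyl]ethoxy}phenol
Product: 13 (3S)-3-[4-methoxy-2-(methoxymethoxy)-5-(3-methylbut-2-en-1-yl)phenyl]-2,3-dihydrospiro[chromene-4,2'-[1,3]dithian]-7-ol, via dithianylium phosphate ion pair 12 (not isolated)
Conditions: 3,3'-bis(2,4,6-triisopropylphenyl)-1,1'-binaphthyl-2,2'-diyl hydrogen phosphate (10 mol%, enantiomer giving the 3S configuration), toluene (0.02 M), 4 Å MS, 0 °C to rt
Reagents that add atoms: none
Why: Proposed new method: the chiral acid protonates the electron-rich C3=C4 bond of 11 at C3 to give the C4 1,3-dithian-2-ylium ion 12 paired with the chiral phosphate, C4a of ring A attacks C4, and the phosphate removes the arenium proton and is regenerated as the acid. The closest known reaction types are the chiral-phosphoric-acid-catalysed asymmetric protonation of ketene dithioacetals with capture of the cation by a tethered hydroxyl group, and the racemic Brønsted-acid cyclisation of ketene dithioacetals onto arenes; new is their union with an arene carbon as terminator. Ring C closes in a 6-exo-trig Friedel–Crafts spiro-alkylation at the C=S+ carbon. The C3 stereocentre is under catalyst control: the proton is delivered to one enantiotopic face of the alkene inside the chiral ion pair, and if protonation is reversible the same phosphate, hydrogen-bonded to the 7-OH, selects the faster-cyclising cation. The step needs chemoselective protonation of the ketene dithioacetal over the prenyl alkene (secured by its far higher basicity), attack at C4a and not at the carbon between the two ring A oxygens (secured by para-activation from the 7-OH and the bulk of the forming spiro centre), and no oxygen capture (secured by the MOM group on the 2'-oxygen). Because C4 emerges as a dithioketal, C3 cannot epimerise until the last step.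

Step 7
Reactants: 13 (3S)-3-[4-methoxy-2-(methoxymethoxy)-5-(3-methylbut-2-en-1-yl)phenyl]-2,3-dihydrospiro[chromene-4,2'-[1,3]dithian]-7-ol
Product: 14 (3S)-3-[2-hydroxy-4-methoxy-5-(3-methylbut-2-en-1-yl)phenyl]-2,3-dihydrospiro[chromene-4,2'-[1,3]dithian]-7-ol
Conditions: 3 M HCl (aq), MeOH/THF, 40 °C
Reagents that add atoms: none
Why: Acid-catalysed acetal exchange with methanol removes the MOM group while C3 is still non-enolisable, the dithioketal is acid-stable, and the prenyl group has no ortho hydroxyl to cyclise onto.

Step 8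
Reactants: 14 (3S)-3-[2-hydroxy-4-methoxy-5-(3-methylbut-2-en-1-yl)phenyl]-2,3-dihydrospiro[chromene-4,2'-[1,3]dithian]-7-ol
Product: 15 (3S)-7-hydroxy-3-[2-hydroxy-4-methoxy-5-(3-methylbut-2-en-1-yl)phenyl]-2,3-dihydro-4H-chromen-4-one
Conditions: MeI (10 equiv), CaCO3, MeCN/H2O (4:1), 40 °C, dark
Reagents that add atoms: water, O
Why: Alkylative dithioketal hydrolysis (S-methylation, opening to the thionium ion stabilised by the para 7-oxygen, hydration) should unmask the C4 ketone under buffered, near-neutral conditions that leave the prenyl alkene and the now enolisable C3 centre untouched.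

**Compound list**

1 | 1-(5-bromo-2-hydroxy-4-methoxyphenyl)ethanone | CC(=O)c1cc(Br)c(OC)cc1O | starting material
2 | 1-[5-bromo-4-methoxy-2-(methoxymethoxy)phenyl]ethanone | CC(=O)c1cc(Br)c(OC)cc1OCOC | intermediate
3 | {1-[5-bromo-4-methoxy-2-(methoxymethoxy)phenyl]ethenyl}oxy(trimethyl)silane (not isolated) | C=C(O[Si](C)(C)C)c1cc(Br)c(OC)cc1OCOC | intermediate
4 | 2-bromo-1-[5-bromo-4-methoxy-2-(methoxymethoxy)phenyl]ethanone | BrCC(=O)c1cc(Br)c(OC)cc1OCOC | intermediate
5 | resorcinol (benzene-1,3-diol) | Oc1cccc(O)c1 | starting material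
6 | 1-[5-bromo-4-methoxy-2-(methoxymethoxy)phenyl]-2-(3-hydroxyphenoxy)ethanone | O=C(COc1cccc(O)c1)c1cc(Br)c(OC)cc1OCOC | intermediate
7 | tributyl(3-methylbut-2-en-1-yl)stannane | CCCC[Sn](CCCC)(CCCC)CC=C(C)C | starting material
8 | 2-(3-hydroxyphenoxy)-1-[4-methoxy-2-(methoxymethoxy)-5-(3-methylbut-2-en-1-yl)phenyl]ethanone | O=C(COc1cccc(O)c1)c1cc(CC=C(C)C)c(OC)cc1OCOC | intermediate
9 | 2-(trimethylsilyl)-1,3-dithiane | C[Si](C)(C)C1SCCCS1 | starting material
10 | dilithium salt of 3-{2-hydroxy-2-[4-methoxy-2-(methoxymethoxy)-5-(3-methylbut-2-en-1-yl)phenyl]-2-[2-(trimethylsilyl)-1,3-dithian-2-yl]ethoxy}phenol (racemic, not isolated) | [Li]Oc1cccc(OCC(O[Li])(c2cc(CC=C(C)C)c(OC)cc2OCOC)C2([Si](C)(C)C)SCCCS2)c1 | intermediate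
11 | 3-{2-(1,3-dithian-2-ylidene)-2-[4-methoxy-2-(methoxymethoxy)-5-(3-methylbut-2-en-1-yl)phenyl]ethoxy}phenol | Oc1cccc(OCC(=C2SCCCS2)c2cc(CC=C(C)C)c(OC)cc2OCOC)c1 | intermediate
12 | 2-{(1S)-2-(3-hydroxyphenoxy)-1-[4-methoxy-2-(methoxymethoxy)-5-(3-methylbut-2-en-1-yl)phenyl]ethyl}-1,3-dithian-2-ylium, cation of the ion pair with the phosphate of the catalyst (not isolated) | COc1cc(OCOC)c([C@@H](COc2cccc(O)c2)C2=[S+]CCCS2)cc1CC=C(C)C | intermediate
13 | (3S)-3-[4-methoxy-2-(methoxymethoxy)-5-(3-methylbut-2-en-1-yl)phenyl]-2,3-dihydrospiro[chromene-4,2'-[1,3]dithian]-7-ol | COc1cc(OCOC)c([C@H]2COc3cc(O)ccc3C24SCCCS4)cc1CC=C(C)C | intermediate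
14 | (3S)-3-[2-hydroxy-4-methoxy-5-(3-methylbut-2-en-1-yl)phenyl]-2,3-dihydrospiro[chromene-4,2'-[1,3]dithian]-7-ol | COc1cc(O)c([C@H]2COc3cc(O)ccc3C24SCCCS4)cc1CC=C(C)C | intermediate
15 | (3S)-7-hydroxy-3-[2-hydroxy-4-methoxy-5-(3-methylbut-2-en-1-yl)phenyl]-2,3-dihydro-4H-chromen-4-one | COc1cc(O)c([C@H]2COc3cc(O)ccc3C2=O)cc1CC=C(C)C | target

**Step count and risks**

Total step count: 8. Longest linear sequence: 8 steps (1 to 15).

Steps most likely to fail:

Step 6 (proposed new method). The dithianylium ion pair may be captured too slowly by the arene, so that reversible protonation, intermolecular oxygen capture or hydrolysis to a thioester take over, or face selection in the proton transfer may be poor. The fallback uses known chemistry and moves stereocontrol to the end. It sets out from 11, which is cyclised with an achiral acid (TFA, CH2Cl2, 0 °C; the known cationic cyclisation of ketene dithioacetals onto arenes) to the racemic MOM-protected spiro dithioketal F1. The conditions of steps 7 and 8 then give the racemic phenol dithioketal F2 and the racemic isoflavanone F3. TMSOTf/Et3N converts F3 into the tris(trimethylsilyl) enol ether F4. Catalytic enantioselective protonation of this silyl enol ether follows (chiral 3,3'-diaryl-binaphthyl N-triflyl thiophosphoramide, phenol as stoichiometric proton source, toluene; known for silyl enol ethers of 2-aryl cyclic ketones) and should give the (3S)-ketone bis(trimethylsilyl) ether F5. Methanolysis of the aryl silyl ethers (MeOH, citric acid, 0 °C) brings the route back at 15.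

Step 5. The hindered, strongly basic silyl dithianyl anion may enolise the α-aryloxy ketone instead of adding to it, or the congested β-silyl alkoxide may eliminate incompletely. The fallback sets out from 8 and separates addition from elimination: the organocerium reagent from 2-lithio-1,3-dithiane and CeCl3 (low basicity) should add to give the tertiary dithianyl carbinol F6. Dehydration with SOCl2/pyridine at 0 °C, with loss of the acidified dithiane C–H, returns to the route at 11.

Step 8. The acidic 7-phenol may be O-methylated by MeI, or a sluggish hydrolysis that has to be forced may erode the configuration at C3. The fallback sets out from 14, which is acetylated (Ac2O, pyridine) to the diacetate dithioketal F7. Fast oxidative dethioketalisation with PhI(OCOCF3)2 (MeCN/H2O, CaCO3, 0 °C) gives the diacetate ketone F8. Near-neutral deacetylation (NH4OAc, aqueous MeOH, rt) comes back at 15.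

**Further compounds**

F1 | step 6 | racemic 3-[4-methoxy-2-(methoxymethoxy)-5-(3-methylbut-2-en-1-yl)phenyl]-2,3-dihydrospiro[chromene-4,2'-[1,3]dithian]-7-ol | COc1cc(OCOC)c(C2COc3cc(O)ccc3C24SCCCS4)cc1CC=C(C)C
F2 | step 6 | racemic 3-[2-hydroxy-4-methoxy-5-(3-methylbut-2-en-1-yl)phenyl]-2,3-dihydrospiro[chromene-4,2'-[1,3]dithian]-7-ol | COc1cc(O)c(C2COc3cc(O)ccc3C24SCCCS4)cc1CC=C(C)C
F3 | step 6 | racemic 7-hydroxy-3-[2-hydroxy-4-methoxy-5-(3-methylbut-2-en-1-yl)phenyl]-2,3-dihydro-4H-chromen-4-one | COc1cc(O)c(C2COc3cc(O)ccc3C2=O)cc1CC=C(C)C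
F4 | step 6 | 3-[4-methoxy-5-(3-methylbut-2-en-1-yl)-2-(trimethylsilyloxy)phenyl]-4,7-bis(trimethylsilyloxy)-2H-chromene | COc1cc(O[Si](C)(C)C)c(C2=C(O[Si](C)(C)C)c3ccc(O[Si](C)(C)C)cc3OC2)cc1CC=C(C)C
F5 | step 6 | (3S)-3-[4-methoxy-5-(3-methylbut-2-en-1-yl)-2-(trimethylsilyloxy)phenyl]-7-(trimethylsilyloxy)-2,3-dihydro-4H-chromen-4-one | COc1cc(O[Si](C)(C)C)c([C@H]2COc3cc(O[Si](C)(C)C)ccc3C2=O)cc1CC=C(C)C
F6 | step 5 | racemic 3-{2-(1,3-dithian-2-yl)-2-hydroxy-2-[4-methoxy-2-(methoxymethoxy)-5-(3-methylbut-2-en-1-yl)phenyl]ethoxy}phenol | OC(COc1cccc(O)c1)(c1cc(CC=C(C)C)c(OC)cc1OCOC)C1SCCCS1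
F7 | step 8 | (3S)-3-[2-acetoxy-4-methoxy-5-(3-methylbut-2-en-1-yl)phenyl]-2,3-dihydrospiro[chromene-4,2'-[1,3]dithian]-7-yl acetate | COc1cc(OC(C)=O)c([C@H]2COc3cc(OC(C)=O)ccc3C24SCCCS4)cc1CC=C(C)C
F8 | step 8 | (3S)-3-[2-acetoxy-4-methoxy-5-(3-methylbut-2-en-1-yl)phenyl]-4-oxo-3,4-dihydro-2H-chromen-7-yl acetate | COc1cc(OC(C)=O)c([C@H]2COc3cc(OC(C)=O)ccc3C2=O)cc1CC=C(C)C
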